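If I want the share of J.L in these flasks, I follow where L goes. Z turns into L, J or X takes L, J.L relaxes to Q, and X also pairs off with itself.

| flask | Z | J | X | time | remark |
|---|---|---|---|---|---|
| grey | 0.11 M (in portions, 5, over 3.0 min) | 1.80 equiv | 4.00 equiv | 15 min | first portion at the start, last at 3.0 min |
| red | 0.11 M (fed, over 3.0 min) | 1.80 equiv | 4.00 equiv | 15 min | all else is in the flask from the start; the feed brings no volume worth counting |
| amber | 0.11 M | 1.80 equiv | 4.00 equiv (fed, over 3.0 min) | 15 min | all else is in the flask from the start; the feed brings no volume worth counting |
| violet | 0.11 M | 1.80 equiv | 4.00 equiv | 15 min | everything together at the start |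

- which flask leads in share of J.L in J.L plus X.L ("all alike" within 1.5 percentage points) (grey / red / amber / violet / all alike)
- share of J.L in J.L plus X.L at the end, grey
- share of J.L in J.L plus X.L at the end, red
- share of J.L in J.L plus X.L at the end, amber
- share of J.L in J.L plus X.L at the end, violet

- two of one species on the left: rate k times its square, two consumed each time
- run time (grey): 15 min

In violet, L has a half-life of 0.21 min against J alone, shorter than the 1.4 min of Z, so each L meets the concentrations of its moment of birth. I carry the capture ratio, or selectivity factor: L taken by J per L taken by X, which is 0.284 /M/s times cJ over 0.119 /M/s times cX. With charged concentrations, violet gives 1.07.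

In amber, cX climbs in a straight line during the feed, while births of L fall exponentially. Capture is curved in cX, so I average J's fraction of L over the births by Simpson's rule, not the ratio at a mean cX. That gives J 0.708 of L, so the amber ratio is 2.43. I neglect the J consumed. I also neglect X pairing off, whose first half-life of 8.65 min is longer than the mean life of Z, 2.02 min.

J.L and Q relax in 0.817 min, much shorter than the 15 min run, so they stand at their equilibrium constant 1.3. The share is then the ratio over the ratio plus 2.30. That gives 31.8% for violet and 51.4% for amber. I stop there and reckon neither grey nor red.

The forecast names amber and gives 36.8% for grey, 37% for red, 47% for amber and 34.2% for violet, reasoning that “feeding X slowly gives J a large early advantage”. My 51.4% for amber stands above its figure, and my 31.8% for violet stands below its figure.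

The simulation gives 37.0% for grey, 37.1% for red, 45.1% for amber and 34.2% for violet, so amber leads, as forecast.

    X + L → X.L (k1 = 0.119 /M/s)
    2 X → X2 (k2 = 0.00219 /M/s)
    Z → L (k3 = 0.00824 /s)
    J.L ⇌ Q (K4 = 1.3, k4 = 0.00799 /s)
    J + L → J.L (k5 = 0.284 /M/s)

At the end, amber holds J.L 28.4%, Q 36.9% and X.L 34.6% of the Z charged, a capture ratio read at 1.89 against my 2.43. The neighbour is amber with 1.10 equiv of J instead of 1.80 equiv. The charged ratio falls to 0.656, and the same average gives J 0.614 of L, so I reckon a ratio of 1.59 and a share of 40.9%. That neighbour ends with J.L 22.4%, Q 29.1% and X.L 48.4%, a ratio read at 1.06, and its share is 31.7%.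

All constants are made up.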